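Ring D is disconnected from ring B at the C4'–O, C3'–C and O–CMe2 bonds. A 3-methoxyaryne and 3-methylbut-2-enal combine by [2+2] addition, oxete opening and oxa-6π closure, so one operation forms three bonds and the chromene. The methoxy group at the future C2', next to the aryne, places the carbon arm on C3' and the oxygen on C4'. The aryne precursor is an ortho-silylaryl triflate that already carries bromine at the future C1', the only carbon flanked by OMe and OMOM, because C1' and C5' are hard to tell apart once ring D exists. Negishi coupling with a 3-iodochromone, hydrogenation and MOM cleavage complete the target.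

Key step: step 7

Remark: in the finished chromane, C6 (C1' of ring B) and C8 (C5') both lie between two oxygen substituents and C8 is the less hindered, so the coupling handle is set as a bromine on the aryne precursor, where it is a spectator in the key step.

Step 1
Reactants: 1 methoxyhydroquinone (2-methoxybenzene-1,4-diol)
Product: 2 2-methoxy-4-(methoxymethoxy)phenol
Conditions: MOMCl (1.0 equiv), i-Pr2NEt, CH2Cl2, −20 → 0 °C, under N2
Reagents that add atoms: chloromethyl methyl ether, COCCl
Why: MOM etherification (Williamson-type O-alkylation) should occur at the C4 hydroxyl, which is the more acidic and unhindered one, whereas the C1 hydroxyl is flanked by and hydrogen-bonded to the methoxy group; the bis-ether and the minor regioisomer are removable by chromatography.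

Step 2
Reactants: 2 2-methoxy-4-(methoxymethoxy)phenol
Product: 3 2-methoxy-4-(methoxymethoxy)phenyl N,N-diethylcarbamate
Conditions: NaH, THF, 0 °C; Et2NCOCl, 0 °C → rt
Reagents that add atoms: N,N-diethylcarbamoyl chloride, CCN(CC)C(Cl)=O
Why: O-carbamoylation of the sodium phenoxide is a standard acylation and places the strongest oxygen-based directing group for ortho-metalation on C1.

Step 3
Reactants: 3 2-methoxy-4-(methoxymethoxy)phenyl N,N-diethylcarbamate
Product: 5 2-methoxy-4-(methoxymethoxy)-6-(trimethylsilyl)phenyl N,N-diethylcarbamate, via aryllithium 4 (not isolated)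
Conditions: s-BuLi, TMEDA, THF, −78 °C; Me3SiCl, −78 °C → rt
Reagents that add atoms: chlorotrimethylsilane, C[Si](C)(C)Cl
Why: In this directed ortho-metalation the O-carbamate, which outranks OMOM and OMe as a directing group, should guide s-BuLi at −78 °C to C6, its only free ortho position, and the aryllithium is silylated in the cold before an anionic Fries shift can set in.

Step 4
Reactants: 5 2-methoxy-4-(methoxymethoxy)-6-(trimethylsilyl)phenyl N,N-diethylcarbamate
Product: 7 3-bromo-2-methoxy-4-(methoxymethoxy)-6-(trimethylsilyl)phenyl N,N-diethylcarbamate, via aryllithium 6 (not isolated)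
Conditions: s-BuLi, TMEDA, THF, −78 °C; BrCCl2CCl2Br, −78 °C → rt
Reagents that add atoms: 1,2-dibromo-1,1,2,2-tetrachloroethane, BrC(Cl)(Cl)C(Cl)(Cl)Br
Why: A second directed ortho-metalation should remove the proton at C3, the only one flanked by two alkoxy donors (OMe and OMOM), since the carbamate has no ortho hydrogen left and C5 is shielded by the silyl group; the aryllithium is then brominated by the positive-bromine donor.

Step 5
Reactants: 7 3-bromo-2-methoxy-4-(methoxymethoxy)-6-(trimethylsilyl)phenyl N,N-diethylcarbamate
Product: 8 3-bromo-2-methoxy-4-(methoxymethoxy)-6-(trimethylsilyl)phenol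
Conditions: Cp2Zr(H)Cl (3 equiv), THF, rt; aq. NaHCO3
Reagents that add atoms: none
Why: Reductive cleavage of the aryl O-carbamate by hydrozirconation of its carbonyl group and collapse of the adduct should free the phenol under mild conditions that leave the aryl bromide, the aryl silane and the MOM acetal untouched and that tolerate the two ortho substituents better than hydrolysis would.

Step 6
Reactants: 8 3-bromo-2-methoxy-4-(methoxymethoxy)-6-(trimethylsilyl)phenol
Product: 9 3-bromo-2-methoxy-4-(methoxymethoxy)-6-(trimethylsilyl)phenyl trifluoromethanesulfonate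
Conditions: Tf2O, pyridine, CH2Cl2, 0 °C
Reagents that add atoms: trifluoromethanesulfonic anhydride, O=S(=O)(OS(=O)(=O)C(F)(F)F)C(F)(F)F
Why: O-Sulfonylation (triflation) of the phenol with the anhydride and pyridine gives the ortho-silylaryl triflate, the standard fluoride-triggered aryne precursor, without touching the buffered MOM ether.

Step 7
Reactants: 9 3-bromo-2-methoxy-4-(methoxymethoxy)-6-(trimethylsilyl)phenyl trifluoromethanesulfonate; 10 3-methylbut-2-enal
Product: 14 6-bromo-5-methoxy-7-(methoxymethoxy)-2,2-dimethyl-2H-chromene, via aryne 11 (not isolated), via benzoxete 12 (not isolated), via ortho-quinone methide 13 (not isolated)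
Conditions: CsF (3 equiv), 10 (5 equiv), MeCN, rt
Reagents that add atoms: none
Why: Fluoride attacks silicon and triflate leaves to give aryne 11, whose C–OMe neighbour polarises and distorts the triple bond so that the carbonyl oxygen of 10 adds to the remote aryne carbon and the aryl anion formed next to OMe closes on the carbonyl carbon, giving benzoxete 12 by a formal [2+2] addition. The strained oxete opens by retro-4π electrocyclisation to ortho-quinone methide 13, a 1-oxatriene that closes ring D by thermal oxa-6π electrocyclisation, which forms the O–CMe2 bond and restores the aromaticity of ring B. The closest known reaction type is the fluoride-induced reaction of arynes with α,β-unsaturated aldehydes to give 2H-chromenes, together with the regioselective insertion of 3-methoxyarynes into the C=O bond of formamides. No stereocentre remains, because the sp3 carbon of 12 is lost on ring opening and C2 of the chromene carries two methyl groups. The step needs regioselectivity (oxygen on the future C4', carbon on C3'), which the inductively withdrawing methoxy group beside the aryne should secure while bromine and OMOM are too remote to interfere, and it needs the aldehyde to win over a second aryne, which the excess of 10 should secure.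

Step 8
Reactants: 15 2,4-dihydroxyacetophenone
Product: 16 1-[2-hydroxy-4-(methoxymethoxy)phenyl]ethan-1-one
Conditions: MOMCl (1.1 equiv), i-Pr2NEt, CH2Cl2, 0 °C → rt
Reagents that add atoms: chloromethyl methyl ether, COCCl
Why: MOM etherification should be selective for the C4 hydroxyl because the C2 hydroxyl is held in a hydrogen bond to the ketone and is much less nucleophilic.

Step 9
Reactants: 16 1-[2-hydroxy-4-(methoxymethoxy)phenyl]ethan-1-one
Product: 17 (E)-3-(dimethylamino)-1-[2-hydroxy-4-(methoxymethoxy)phenyl]prop-2-en-1-one
Conditions: Me2NCH(OMe)2, toluene, 100 °C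
Reagents that add atoms: N,N-dimethylformamide dimethyl acetal, COC(OC)N(C)C
Why: Condensation of the methyl ketone with the formamide acetal gives the (E)-enaminone, the usual one-carbon homologation on the way to chromones.

Step 10
Reactants: 17 (E)-3-(dimethylamino)-1-[2-hydroxy-4-(methoxymethoxy)phenyl]prop-2-en-1-one
Product: 18 3-iodo-7-(methoxymethoxy)-4H-chromen-4-one
Conditions: I2, pyridine, CHCl3, rt
Reagents that add atoms: iodine, [I][I]
Why: Iodination at the α-carbon of the enaminone triggers attack of the phenol on the iminium carbon and loss of dimethylamine (iodine-mediated cyclisation of 2-hydroxyphenyl enaminones to 3-iodochromones), and pyridine buffers the acid so that the MOM ether survives.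

Step 11
Reactants: 14 6-bromo-5-methoxy-7-(methoxymethoxy)-2,2-dimethyl-2H-chromene; 18 3-iodo-7-(methoxymethoxy)-4H-chromen-4-one
Product: 21 3-[5-methoxy-7-(methoxymethoxy)-2,2-dimethyl-2H-chromen-6-yl]-7-(methoxymethoxy)-4H-chromen-4-one, via aryllithium 19 (not isolated), via arylzinc chloride 20 (not isolated)
Conditions: n-BuLi, THF, −78 °C; ZnCl2, −78 °C → rt; 18, Pd2(dba)3 (2 mol %), SPhos (8 mol %), THF, 50 °C
Reagents that add atoms: none
Why: Bromine–lithium exchange fixes the metal at C6 without any choice of site, transmetalation to zinc tames the nucleophile so that it does not add to the chromone, and Negishi coupling with a bulky electron-rich biarylphosphine on palladium should join the doubly ortho-substituted arylzinc to the reactive C3–I bond of 18.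

Step 12
Reactants: 21 3-[5-methoxy-7-(methoxymethoxy)-2,2-dimethyl-2H-chromen-6-yl]-7-(methoxymethoxy)-4H-chromen-4-one
Product: 22 3-[5-methoxy-7-(methoxymethoxy)-2,2-dimethyl-3,4-dihydro-2H-chromen-6-yl]-7-(methoxymethoxy)-4H-chromen-4-one
Conditions: H2 (1 atm), 10% Pd/C, EtOAc, rt, stopped after uptake of 1 equiv
Reagents that add atoms: none
Why: Heterogeneous catalytic hydrogenation should saturate the cis-disubstituted styrene-type C3=C4 bond of the chromene well before the trisubstituted vinylogous-ester C2=C3 bond of the chromone, which is conjugated and shielded by the doubly ortho-substituted ring B, as is usual when pyranoisoflavones are converted into their dihydro derivatives.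

Step 13
Reactants: 22 3-[5-methoxy-7-(methoxymethoxy)-2,2-dimethyl-3,4-dihydro-2H-chromen-6-yl]-7-(methoxymethoxy)-4H-chromen-4-one
Product: 23 glycyrrhizaisoflavone C, 7-hydroxy-3-(7-hydroxy-5-methoxy-2,2-dimethyl-3,4-dihydro-2H-chromen-6-yl)-4H-chromen-4-one
Conditions: 3 M HCl, MeOH, 50 °C
Reagents that add atoms: none
Why: Acid-catalysed acetal cleavage should remove both MOM ethers, while the aryl methyl ether, the chromane ether and the chromone are stable to dilute acid; the target has no stereocentre.

Compound list
1 | methoxyhydroquinone (2-methoxybenzene-1,4-diol) | COc1cc(O)ccc1O | starting material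
2 | 2-methoxy-4-(methoxymethoxy)phenol | COCOc1ccc(O)c(OC)c1 | intermediate
3 | 2-methoxy-4-(methoxymethoxy)phenyl N,N-diethylcarbamate | CCN(CC)C(=O)Oc1ccc(OCOC)cc1OC | intermediate
4 | [2-(diethylcarbamoyloxy)-3-methoxy-5-(methoxymethoxy)phenyl]lithium (aryllithium, not isolated) | CCN(CC)C(=O)Oc1c([Li])cc(OCOC)cc1OC | intermediate
5 | 2-methoxy-4-(methoxymethoxy)-6-(trimethylsilyl)phenyl N,N-diethylcarbamate | CCN(CC)C(=O)Oc1c([Si](C)(C)C)cc(OCOC)cc1OC | intermediate
6 | [3-(diethylcarbamoyloxy)-2-methoxy-6-(methoxymethoxy)-4-(trimethylsilyl)phenyl]lithium (aryllithium, not isolated) | CCN(CC)C(=O)Oc1c([Si](C)(C)C)cc(OCOC)c([Li])c1OC | intermediate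
7 | 3-bromo-2-methoxy-4-(methoxymethoxy)-6-(trimethylsilyl)phenyl N,N-diethylcarbamate | CCN(CC)C(=O)Oc1c([Si](C)(C)C)cc(OCOC)c(Br)c1OC | intermediate
8 | 3-bromo-2-methoxy-4-(methoxymethoxy)-6-(trimethylsilyl)phenol | COCOc1cc([Si](C)(C)C)c(O)c(OC)c1Br | intermediate
9 | 3-bromo-2-methoxy-4-(methoxymethoxy)-6-(trimethylsilyl)phenyl trifluoromethanesulfonate | COCOc1cc([Si](C)(C)C)c(OS(=O)(=O)C(F)(F)F)c(OC)c1Br | intermediate
10 | 3-methylbut-2-enal | CC(C)=CC=O | starting material
11 | 4-bromo-3-methoxy-5-(methoxymethoxy)benzyne (aryne, not isolated) | COCOC1=CC#CC(OC)=C1Br | intermediate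
12 | 4-bromo-3-methoxy-5-(methoxymethoxy)-2-(2-methylprop-1-en-1-yl)-2H-benzoxete (racemic, not isolated) | COCOc1cc2OC(C=C(C)C)c2c(OC)c1Br | intermediate
13 | 4-bromo-5-methoxy-3-(methoxymethoxy)-6-(3-methylbut-2-en-1-ylidene)cyclohexa-2,4-dien-1-one (ortho-quinone methide, exocyclic alkene geometry not fixed, not isolated) | O=C1C=C(OCOC)C(Br)=C(OC)C1=CC=C(C)C | intermediate
14 | 6-bromo-5-methoxy-7-(methoxymethoxy)-2,2-dimethyl-2H-chromene | COCOc1cc2OC(C)(C)C=Cc2c(OC)c1Br | intermediate
15 | 2,4-dihydroxyacetophenone | CC(=O)c1ccc(O)cc1O | starting material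
16 | 1-[2-hydroxy-4-(methoxymethoxy)phenyl]ethan-1-one | CC(=O)c1ccc(OCOC)cc1O | intermediate
17 | (E)-3-(dimethylamino)-1-[2-hydroxy-4-(methoxymethoxy)phenyl]prop-2-en-1-one | CN(C)/C=C/C(=O)c1ccc(OCOC)cc1O | intermediate
18 | 3-iodo-7-(methoxymethoxy)-4H-chromen-4-one | COCOc1ccc2c(c1)occ(I)c2=O | intermediate
19 | [5-methoxy-7-(methoxymethoxy)-2,2-dimethyl-2H-chromen-6-yl]lithium (aryllithium, not isolated) | COCOc1cc2OC(C)(C)C=Cc2c(OC)c1[Li] | intermediate
20 | chloro[5-methoxy-7-(methoxymethoxy)-2,2-dimethyl-2H-chromen-6-yl]zinc (arylzinc chloride, not isolated) | COCOc1cc2OC(C)(C)C=Cc2c(OC)c1[Zn]Cl | intermediate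
21 | 3-[5-methoxy-7-(methoxymethoxy)-2,2-dimethyl-2H-chromen-6-yl]-7-(methoxymethoxy)-4H-chromen-4-one | COCOc1ccc2c(c1)occ(-c1c(OCOC)cc3OC(C)(C)C=Cc3c1OC)c2=O | intermediate
22 | 3-[5-methoxy-7-(methoxymethoxy)-2,2-dimethyl-3,4-dihydro-2H-chromen-6-yl]-7-(methoxymethoxy)-4H-chromen-4-one | COCOc1ccc2c(c1)occ(-c1c(OCOC)cc3OC(C)(C)CCc3c1OC)c2=O | intermediate
23 | glycyrrhizaisoflavone C, 7-hydroxy-3-(7-hydroxy-5-methoxy-2,2-dimethyl-3,4-dihydro-2H-chromen-6-yl)-4H-chromen-4-one | COc1c2c(cc(O)c1-c1coc3cc(O)ccc3c1=O)OC(C)(C)CC2 | target

Total step count: 13 steps.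
Longest linear sequence: 10 steps (steps 1 to 7, then 11 to 13); the chromone branch (steps 8 to 10) joins at step 11.

Steps most likely to fail

Risk 1, step 7. The carbonyl oxygen of 10 is a weak nucleophile, so aryne 11 may be consumed by fluoride, by the solvent or by a second aryne before it is trapped, and ortho-quinone methide 13 may add another aryne before it cyclises. The fallback sets out from 9 and builds ring D stepwise. With CsF in DMF the solvent itself should trap the aryne by the same regioselective insertion into a C=O bond, and aqueous work-up should give 3-bromo-6-hydroxy-2-methoxy-4-(methoxymethoxy)benzaldehyde F1. Addition of 2-methylprop-1-en-1-ylmagnesium bromide (2.2 equiv, THF, 0 °C) should give racemic 4-bromo-2-(1-hydroxy-3-methylbut-2-en-1-yl)-3-methoxy-5-(methoxymethoxy)phenol F2. On warming in toluene F2 should lose water to 13, which closes by the same oxa-6π step, and the route is rejoined at 14.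

Risk 2, step 4. The carbamate may steer the base to a silicon-bound methyl group, after which the carbamoyl group migrates, or the base may attack the carbamate carbonyl group, so that ring metalation at C3 stays incomplete. The fallback sets out from 2 and reverses the order in which bromine and silicon are introduced.
- Silylation (i-Pr3SiCl, imidazole, DMF) should give triisopropyl[2-methoxy-4-(methoxymethoxy)phenoxy]silane F3.
- n-BuLi (THF, 0 °C) should remove the proton between OMe and OMOM, and BrCCl2CCl2Br then gives [3-bromo-2-methoxy-4-(methoxymethoxy)phenoxy]triisopropylsilane F4.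
- Bu4NF (THF, 0 °C) releases 3-bromo-2-methoxy-4-(methoxymethoxy)phenol F5.
- NaH and Et2NCOCl give 3-bromo-2-methoxy-4-(methoxymethoxy)phenyl N,N-diethylcarbamate F6.
- Lithium diisopropylamide with Me3SiCl present from the start (THF, −78 °C), a base that does not exchange with aryl bromides, should silylate the only position ortho to the carbamate, and the route is rejoined at 7.

Risk 3, step 11. Transmetalation and reductive elimination at the doubly ortho-substituted arylzinc 20 may be slow, so that protonation of the organometallic, homocoupling or reduction of 18 take over. The fallback sets out from 14 and replaces the zinc reagent by an isolable boron reagent. Aryllithium 19, made as before, is trapped with 2-isopropoxy-4,4,5,5-tetramethyl-1,3,2-dioxaborolane to give 2-[5-methoxy-7-(methoxymethoxy)-2,2-dimethyl-2H-chromen-6-yl]-4,4,5,5-tetramethyl-1,3,2-dioxaborolane F7. F7 is purified and joined to 18 by Suzuki–Miyaura coupling (Pd(OAc)2, SPhos, K3PO4, toluene/water, 60 °C), and the route is rejoined at 21.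

Further compounds
F1 | step 7 | 3-bromo-6-hydroxy-2-methoxy-4-(methoxymethoxy)benzaldehyde | COCOc1cc(O)c(C=O)c(OC)c1Br
F2 | step 7 | 4-bromo-2-(1-hydroxy-3-methylbut-2-en-1-yl)-3-methoxy-5-(methoxymethoxy)phenol (racemic) | COCOc1cc(O)c(C(O)C=C(C)C)c(OC)c1Br
F3 | step 4 | triisopropyl[2-methoxy-4-(methoxymethoxy)phenoxy]silane | COCOc1ccc(O[Si](C(C)C)(C(C)C)C(C)C)c(OC)c1
F4 | step 4 | [3-bromo-2-methoxy-4-(methoxymethoxy)phenoxy]triisopropylsilane | COCOc1ccc(O[Si](C(C)C)(C(C)C)C(C)C)c(OC)c1Br
F5 | step 4 | 3-bromo-2-methoxy-4-(methoxymethoxy)phenol | COCOc1ccc(O)c(OC)c1Br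
F6 | step 4 | 3-bromo-2-methoxy-4-(methoxymethoxy)phenyl N,N-diethylcarbamate | CCN(CC)C(=O)Oc1ccc(OCOC)c(Br)c1OC
F7 | step 11 | 2-[5-methoxy-7-(methoxymethoxy)-2,2-dimethyl-2H-chromen-6-yl]-4,4,5,5-tetramethyl-1,3,2-dioxaborolane | COCOc1cc2OC(C)(C)C=Cc2c(OC)c1B1OC(C)(C)C(C)(C)O1
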